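**Plan**
1. Retrosynthesis: the C2–C3 bond of the dihydropyranone is cut first (reverse of a 1,3 O→C, Petasis–Ferrier-type shift) to give a 4-methylidene-4H-1,3-dioxin; then C4=CH2 goes back to a lactone C4=O (1,3-dioxin-4-one); then the dioxinone is split into (Z)-icos-11-enal and acetylketene; the aldehyde comes from (Z)-icos-11-en-1-ol.
2. Enabling feature: ring O1 is both the oxygen on stereocentre C2 and the enol-ether oxygen of the vinylogous ester O1–C6(Me)=C5–C4(=O)–C3H2. C2 can therefore be an oxocarbenium carbon (C2=O1+) and C3 an enol carbon. A temporary 1,3-dioxin ring, in which C2 is also bound to the C4 enol oxygen, holds both halves in the required (Z)-arrangement and is consumed in the event.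
3. Forward order: chain oxidation, [4+2] construction of the temporary 1,3-dioxin-4-one ring, carbonyl methylenation, then exchange of the acetal C2–O bond for the C2–C3 bond, so the 2,3-dihydro-4H-pyran-4-one ring arises last.
4. Stereochemistry: the (Z)-alkene is bought and never touched. C2 is made racemic in the dioxinone, erased on ionisation and set in the last step by a chiral counteranion (enantioconvergent), so no auxiliary or resolution is needed.

Key step: step 4

Assumption: the confined chiral imidodiphosphorimidate (IDPi) acid is taken as an available catalyst; its sense of induction on this new substrate class cannot be predicted with certainty, so the antipode that gives the (R)-product is identified in a first run and then used.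

**Step 1**
Reactants: 1 (11Z)-icos-11-en-1-ol
Product: 2 (11Z)-icos-11-enal
Conditions: TEMPO (10 mol%), PhI(OAc)2 (1.1 equiv), CH2Cl2, rt
Reagents that add atoms: none
Why: TEMPO/PhI(OAc)2 (oxoammonium) oxidation should stop cleanly at the aldehyde and leave the isolated (Z)-alkene untouched; no stereocentre is formed.

**Step 2**
Reactants: 2 (11Z)-icos-11-enal; 3 2,2,6-trimethyl-4H-1,3-dioxin-4-one
Product: 5 rac-6-methyl-2-[(10Z)-nonadec-10-en-1-yl]-4H-1,3-dioxin-4-one, via acetylketene 4 (not isolated)
Conditions: 3 (2 equiv), toluene, 110 °C, N2 sweep (acetone removed)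
Reagents that add atoms: none
Why: Thermal retro-[4+2] of 3 expels acetone and gives acetylketene 4, which the aldehyde C=O should trap in a hetero-Diels–Alder ([4+2]) cycloaddition (dioxinone carbonyl exchange) while the volatile acetone leaves the equilibrium; C2 forms racemic, which is harmless because this centre is erased in step 4.

**Step 3**
Reactants: 5 rac-6-methyl-2-[(10Z)-nonadec-10-en-1-yl]-4H-1,3-dioxin-4-one
Product: 6 rac-6-methyl-4-methylidene-2-[(10Z)-nonadec-10-en-1-yl]-4H-1,3-dioxine
Conditions: Cp2TiMe2 (2.5 equiv), toluene/THF, 65 °C, dark; pentane, filtration through basic Al2O3 (1% Et3N); used at once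
Reagents that add atoms: dimethyltitanocene (Petasis reagent), C[Ti](C)(C1C=CC=C1)C1C=CC=C1
Why: Petasis methylenation: Cp2Ti=CH2 formed thermally from Cp2TiMe2 should add [2+2] to the lactone carbonyl and cyclorevert to the exocyclic enol ether under neutral, aprotic conditions that spare the acetal, the acidic C6-methyl group and the unstrained (Z)-alkene; no stereocentre is formed.

**Step 4**
Reactants: 6 rac-6-methyl-4-methylidene-2-[(10Z)-nonadec-10-en-1-yl]-4H-1,3-dioxine
Product: 9 (2R)-6-methyl-2-[(10Z)-nonadec-10-en-1-yl]-2,3-dihydro-4H-pyran-4-one, via ring-opened oxocarbenium ion 7 (not isolated), via O-silylated pyranone cation 8 (not isolated)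
Conditions: (S,S)- or (R,R)-IDPi (3 mol%), methallyl-SiMe3 (6 mol%, silylates the catalyst and scavenges protons), toluene, strictly anhydrous, −78 → −40 °C; Et3N quench
Reagents that add atoms: none
Why: Proposed new method: the silylated chiral imidodiphosphorimidate (a chiral counterpart of TMSOTf) should silylate the enol-ether oxygen O3 of racemic 6 and ionise the C2–O3 bond, so that both enantiomers give the same achiral 2-oxonia-triene 7 (C2=O1+ joined through the ring-derived (Z)-C5=C6 bond to the silyl enol ether C3=C4) inside the chiral anion, after which C3 adds to C2 to give 8 and silyl transfer from 8 to the next molecule of 6 releases 9 in an atom-economic isomerisation. The closest known reaction types are the Lewis acid-promoted (Me2AlCl, TMSOTf) Petasis–Ferrier rearrangement of 4-methylene-1,3-dioxanes, the chiral phosphoric acid-catalysed aza-Petasis–Ferrier rearrangement and silylium counteranion-directed Mukaiyama aldol and hetero-Diels–Alder reactions of aliphatic aldehydes. The pyranone ring closes 6-(enolendo)-endo-trig, which can also be viewed as a 6π-electrocyclisation of the 2-oxonia-triene. C2, the only stereocentre, is set by the confined chiral counteranion, which covers one face of the planar oxocarbenium carbon; the racemic acetal centre of 6 is erased on ionisation, which makes the step enantioconvergent. The step needs enantioface selectivity, C–C instead of C–O recombination and no Prins reaction at the chain alkene; the substrate secures the last two, because return of O3 or ionisation at O1 (which could only close a four-membered ring) merely regenerates 6 while attack by C3 is irreversible (a C=O bond is gained), the (Z)-C5=C6 geometry fixed by the former ring holds C3 next to C2, and nine methylene groups separate the alkene from C2, whereas enantioface selectivity rests on the catalyst pocket alone.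

**Compound list**
1 | (11Z)-icos-11-en-1-ol | CCCCCCCC/C=C\CCCCCCCCCCO | starting material
2 | (11Z)-icos-11-enal | CCCCCCCC/C=C\CCCCCCCCCC=O | intermediate
3 | 2,2,6-trimethyl-4H-1,3-dioxin-4-one | CC1=CC(=O)OC(C)(C)O1 | starting material
4 | acetylketene (3-oxobut-1-en-1-one; formed in the flask, not isolated) | CC(=O)C=C=O | intermediate
5 | rac-6-methyl-2-[(10Z)-nonadec-10-en-1-yl]-4H-1,3-dioxin-4-one | CCCCCCCC/C=C\CCCCCCCCCC1OC(C)=CC(=O)O1 | intermediate
6 | rac-6-methyl-4-methylidene-2-[(10Z)-nonadec-10-en-1-yl]-4H-1,3-dioxine | CCCCCCCC/C=C\CCCCCCCCCC1OC(C)=CC(=C)O1 | intermediate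
7 | [(11Z)-icos-11-en-1-ylidene][(2Z)-4-(trimethylsilyloxy)penta-2,4-dien-2-yl]oxonium, ion pair with the chiral IDPi anion (not isolated) | CCCCCCCC/C=C\CCCCCCCCCC=[O+]/C(C)=C\C(=C)O[Si](C)(C)C | intermediate
8 | (2R)-6-methyl-2-[(10Z)-nonadec-10-en-1-yl]-4-(trimethylsilyloxy)-2,3-dihydropyrylium, IDPi salt (not isolated) | CCCCCCCC/C=C\CCCCCCCCC[C@@H]1CC(O[Si](C)(C)C)=CC(C)=[O+]1 | intermediate
9 | (2R)-6-methyl-2-[(10Z)-nonadec-10-en-1-yl]-2,3-dihydro-4H-pyran-4-one | CCCCCCCC/C=C\CCCCCCCCC[C@@H]1CC(=O)C=C(C)O1 | target

**Totals**
Total step count: 4. Longest linear sequence: 4 steps (1 → 2 → 5 → 6 → 9).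

**Steps most likely to fail**

1. Step 4 (Proposed new method). The two faces of a purely aliphatic oxocarbenium ion may be discriminated poorly. The catalyst may be arrested because the silyl group stays on the Lewis-basic vinylogous ester of the product. Adventitious acid may protonate the exocyclic methylene carbon, leading to hydrolysis or cationic oligomerisation, and an achiral background rearrangement may erode the selectivity. The fallback uses known chemistry, sets out from 2 and comes back at 9. Commercial 4-(trimethylsilyloxy)pent-3-en-2-one is silylated (LDA, TMSCl, THF, −78 °C) to 2,4-bis(trimethylsilyloxy)penta-1,3-diene F1. A BINOL–Ti(IV)-catalysed vinylogous Mukaiyama aldol addition of F1 to 2, with the BINOL antipode that delivers the (R)-carbinol, should give (6R,16Z)-2,6-bis(trimethylsilyloxy)pentacosa-2,16-dien-4-one F2. TFA in CH2Cl2 should remove both silyl groups to give (6R,16Z)-6-hydroxypentacos-16-ene-2,4-dione F3, which under the same acid should close by hemiketalisation at the distal carbonyl and loss of water to 9; the carbinol centre is not touched.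

2. Step 3. Carbene addition to the deactivated (vinylogous carbonate) carbonyl may be slow enough for thermal cycloreversion of the dioxinone to compete. The exo-methylene acetal may hydrolyse or rearrange prematurely, and then racemically, on the titanium residues or during isolation. The fallback sets out from 2 and comes back at 9 by a reagent-controlled boron aldol route to dihydropyranones. Acetylacetone is converted ((COCl)2, cat. DMF, CH2Cl2) into 4-chloropent-3-en-2-one F4. Its diisopinocampheylboron enolate (Ipc2BCl antipode chosen for the (R)-carbinol, iPr2NEt, Et2O, −78 °C) should add to 2 and give, after oxidative work-up, (6R,16Z)-2-chloro-6-hydroxypentacosa-2,16-dien-4-one F5. iPr2NEt/TMSOTf in CH2Cl2 should then close the ring by 6-endo oxa-Michael addition and loss of chloride to give 9.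

3. Step 2. At 110 °C, aldol self-condensation of the enolisable aldehyde and dimerisation of acetylketene may outrun the cycloaddition, and the exchange may stall while acetone is retained. The fallback sets out from 2 and comes back at 5; it builds the ring by acetalisation at the saturated level and dehydrogenates afterwards. rac-3-Hydroxybutanoic acid and 2 (cat. PPTS, azeotropic removal of water) should give 6-methyl-2-[(10Z)-nonadec-10-en-1-yl]-1,3-dioxan-4-one F6 (racemic, mainly cis; its ring stereochemistry is immaterial). The lithium enolate (LDA, THF, −78 °C) is trapped with PhSeSePh, which does not attack the alkene, to give 6-methyl-2-[(10Z)-nonadec-10-en-1-yl]-5-(phenylselanyl)-1,3-dioxan-4-one F7. Oxidation (H2O2, pyridine, CH2Cl2, 0 °C) and selenoxide syn-elimination towards C6, the only β-hydrogen, should give 5.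

**Further compounds**
F1 | step 4 | 2,4-bis(trimethylsilyloxy)penta-1,3-diene | C=C(O[Si](C)(C)C)C=C(C)O[Si](C)(C)C
F2 | step 4 | (6R,16Z)-2,6-bis(trimethylsilyloxy)pentacosa-2,16-dien-4-one | CCCCCCCC/C=C\CCCCCCCCC[C@@H](O[Si](C)(C)C)CC(=O)C=C(C)O[Si](C)(C)C
F3 | step 4 | (6R,16Z)-6-hydroxypentacos-16-ene-2,4-dione | CCCCCCCC/C=C\CCCCCCCCC[C@@H](O)CC(=O)CC(=O)C
F4 | step 3 | 4-chloropent-3-en-2-one | CC(Cl)=CC(C)=O
F5 | step 3 | (6R,16Z)-2-chloro-6-hydroxypentacosa-2,16-dien-4-one | CCCCCCCC/C=C\CCCCCCCCC[C@@H](O)CC(=O)C=C(C)Cl
F6 | step 2 | rac-6-methyl-2-[(10Z)-nonadec-10-en-1-yl]-1,3-dioxan-4-one | CCCCCCCC/C=C\CCCCCCCCCC1OC(C)CC(=O)O1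
F7 | step 2 | 6-methyl-2-[(10Z)-nonadec-10-en-1-yl]-5-(phenylselanyl)-1,3-dioxan-4-one | CCCCCCCC/C=C\CCCCCCCCCC1OC(C)C([Se]c2ccccc2)C(=O)O1
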